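**Retrosynthetic overview**
1. Target ⇐ one hydrogenation that saturates a C6 alkynyl carbinol side chain and removes three benzyl ethers.
2. Side chain ⇐ Sonogashira coupling of a 6-iodoflavone with 2-methylbut-3-yn-2-ol; the iodide ⇐ iodination ortho to the free, chelated 5-OH of the flavone.
3. Flavone ⇐ key disconnection at the O1–C2 bond of ring C: a phenolic oxygen closes onto the enone carbon of a chalcone-type intermediate made in the same flask from a 2,6-dihydroxyacetophenone (ring A) and 2,4-bis(benzyloxy)benzaldehyde (ring B). The two ortho hydroxyls are equivalent, so closure gives one product and turns them into O1 and the 5-OH that later steers substitution to C6.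
4. Ring A piece ⇐ 4-O-monobenzylation of 2',4',6'-trihydroxyacetophenone.
5. Ring order: rings A and B come from the starting materials; ring C is the only ring formed (step 2).

Assumption: the target has no stereocentre and no stereogenic double bond, so there is nothing to control; 2,4-bis(benzyloxy)benzaldehyde is taken as a catalogue chemical.

**Route**

Step 1
Reactants: 1 1-(2,4,6-trihydroxyphenyl)ethan-1-one (2',4',6'-trihydroxyacetophenone)
Product: 2 1-[4-(benzyloxy)-2,6-dihydroxyphenyl]ethan-1-one
Conditions: BnBr (1.0 equiv), K2CO3 (1.05 equiv), DMF, 0 °C to rt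
Reagents that add atoms: benzyl bromide (BrCc1ccccc1)
Why: Williamson ether synthesis in which the 4-OH, the most acidic hydroxyl and the only one not hydrogen-bonded to the carbonyl, is alkylated preferentially by one equivalent of base and halide, leaving the two chelated ortho hydroxyls free; no stereocentre is formed.

Step 2
Reactants: 2 1-[4-(benzyloxy)-2,6-dihydroxyphenyl]ethan-1-one, 3 2,4-bis(benzyloxy)benzaldehyde
Product: 8 7-(benzyloxy)-2-[2,4-bis(benzyloxy)phenyl]-5-hydroxy-4H-chromen-4-one, via acetophenone difluoroboron chelate 4 (not isolated), via chalcone difluoroboron chelate 5 (not isolated), via flavanone difluoroboron chelate 6 (not isolated), via flavone difluoroboron chelate 7 (not isolated)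
Conditions: BF3·OEt2 (1.1 equiv), PhMe, 50 °C; then 3, piperidine (30 mol%), 70 °C; then DDQ (1.1 equiv), 40 °C; then NaOAc, MeOH/H2O, 60 °C
Reagents that add atoms: none
Why: Proposed new method: a boron-templated one-flask annulation in which BF3 chelates the carbonyl and one of the two equivalent ortho hydroxyls of 2 (masking the future 5-OH and acidifying the methyl group), the chelate condenses with 3 in a Knoevenagel/Claisen–Schmidt manner under piperidinium catalysis, the remaining ortho hydroxyl closes ring C by 6-endo oxa-Michael addition onto the boron-activated enone (the key C–O bond), DDQ abstracts the C2 hydride (benzylic, alpha to oxygen, next to the boron enolate) to give the aromatic flavone chelate with no free phenol exposed to the oxidant, and buffered methanolysis releases the 5-hydroxyflavone; the closest known reaction types are the aldehyde condensations of difluoroboron chelates of o-hydroxyaryl methyl ketones and 1,3-diketones, the oxa-Michael cyclisation of 2'-hydroxychalcones and the quinone dehydrogenation of flavanones, which have not been combined on a 2,6-dihydroxyacetophenone; the C2 centre of 6 is racemic and is destroyed on dehydrogenation.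

Step 3
Reactants: 8 7-(benzyloxy)-2-[2,4-bis(benzyloxy)phenyl]-5-hydroxy-4H-chromen-4-one
Product: 9 7-(benzyloxy)-2-[2,4-bis(benzyloxy)phenyl]-5-hydroxy-6-iodo-4H-chromen-4-one
Conditions: BnMe3N·ICl2 (1.05 equiv), CaCO3, CH2Cl2/MeOH, rt
Reagents that add atoms: benzyltrimethylammonium dichloroiodate (C[N+](C)(C)Cc1ccccc1.Cl[I-]Cl)
Why: Electrophilic aromatic iodination directed by the free, chelated 5-OH to its ortho position C6, the only ring carbon next to a free phenol, while C8 and the ring B positions carry only ether activation and are spared by this mild reagent; no stereocentre is formed.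

Step 4
Reactants: 9 7-(benzyloxy)-2-[2,4-bis(benzyloxy)phenyl]-5-hydroxy-6-iodo-4H-chromen-4-one, 10 2-methylbut-3-yn-2-ol
Product: 11 7-(benzyloxy)-2-[2,4-bis(benzyloxy)phenyl]-5-hydroxy-6-(3-hydroxy-3-methylbut-1-yn-1-yl)-4H-chromen-4-one
Conditions: Pd(PPh3)2Cl2 (3 mol%), CuI (5 mol%), Et3N, THF, rt
Reagents that add atoms: none
Why: Sonogashira coupling, in which the slim terminal alkyne tolerates the two ortho substituents of the aryl iodide and the carbonyl-chelated 5-OH is too poor a nucleophile to cyclise onto the alkyne at room temperature; no stereocentre is formed.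

Step 5
Reactants: 11 7-(benzyloxy)-2-[2,4-bis(benzyloxy)phenyl]-5-hydroxy-6-(3-hydroxy-3-methylbut-1-yn-1-yl)-4H-chromen-4-one
Product: 12 2-(2,4-dihydroxyphenyl)-5,7-dihydroxy-6-(3-hydroxy-3-methylbutyl)-4H-chromen-4-one (target)
Conditions: H2 (1 atm), Pd/C (10 wt%), THF/MeOH, rt
Reagents that add atoms: none
Why: Heterogeneous catalytic hydrogenation saturates the alkyne and hydrogenolyses the three benzyl ethers in one operation, while the C2=C3 bond of the flavone (a vinylogous ester) is reduced far more slowly and the tertiary alcohol is retained; no stereocentre is formed.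

**Compound list**
1 | 1-(2,4,6-trihydroxyphenyl)ethan-1-one | CC(=O)c1c(O)cc(O)cc1O | starting material
2 | 1-[4-(benzyloxy)-2,6-dihydroxyphenyl]ethan-1-one | CC(=O)c1c(O)cc(OCc2ccccc2)cc1O | intermediate
3 | 2,4-bis(benzyloxy)benzaldehyde | O=Cc1ccc(OCc2ccccc2)cc1OCc1ccccc1 | starting material
4 | difluoroboron chelate of 2 (BF2 bridging the carbonyl oxygen and one ortho phenolic oxygen in a six-membered ring; other ortho OH free) | CC1=[O+][B-](F)(F)Oc2cc(OCc3ccccc3)cc(O)c12 | intermediate (not isolated)
5 | difluoroboron chelate of (E)-1-[4-(benzyloxy)-2,6-dihydroxyphenyl]-3-[2,4-bis(benzyloxy)phenyl]prop-2-en-1-one (same BF2 bridge; one ortho OH free) | F[B-]1(F)Oc2cc(OCc3ccccc3)cc(O)c2C(/C=C/c2ccc(OCc3ccccc3)cc2OCc2ccccc2)=[O+]1 | intermediate (not isolated)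
6 | difluoroboron chelate of racemic 7-(benzyloxy)-2-[2,4-bis(benzyloxy)phenyl]-5-hydroxychroman-4-one (BF2 bridging O5 and the C4 carbonyl oxygen) | F[B-]1(F)Oc2cc(OCc4ccccc4)cc3OC(c4ccc(OCc5ccccc5)cc4OCc4ccccc4)CC(=[O+]1)c23 | intermediate (not isolated)
7 | difluoroboron chelate of flavone 8 (BF2 bridging O5 and the C4 carbonyl oxygen) | F[B-]1(F)Oc2cc(OCc4ccccc4)cc3OC(c4ccc(OCc5ccccc5)cc4OCc4ccccc4)=CC(=[O+]1)c23 | intermediate (not isolated)
8 | 7-(benzyloxy)-2-[2,4-bis(benzyloxy)phenyl]-5-hydroxy-4H-chromen-4-one | O=c1cc(-c2ccc(OCc3ccccc3)cc2OCc2ccccc2)oc2cc(OCc3ccccc3)cc(O)c12 | intermediate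
9 | 7-(benzyloxy)-2-[2,4-bis(benzyloxy)phenyl]-5-hydroxy-6-iodo-4H-chromen-4-one | O=c1cc(-c2ccc(OCc3ccccc3)cc2OCc2ccccc2)oc2cc(OCc3ccccc3)c(I)c(O)c12 | intermediate
10 | 2-methylbut-3-yn-2-ol | C#CC(C)(C)O | starting material
11 | 7-(benzyloxy)-2-[2,4-bis(benzyloxy)phenyl]-5-hydroxy-6-(3-hydroxy-3-methylbut-1-yn-1-yl)-4H-chromen-4-one | O=c1cc(-c2ccc(OCc3ccccc3)cc2OCc2ccccc2)oc2cc(OCc3ccccc3)c(C#CC(C)(C)O)c(O)c12 | intermediate
12 | 2-(2,4-dihydroxyphenyl)-5,7-dihydroxy-6-(3-hydroxy-3-methylbutyl)-4H-chromen-4-one (achiral) | CC(C)(O)CCc1c(O)cc2oc(-c3ccc(O)cc3O)cc(=O)c2c1O | target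

**Step count**
Total steps: 5. Longest linear sequence: 5 steps (1 → 2 → 8 → 9 → 11 → 12).

**Three steps most likely to fail, with fallbacks**

Step 2 (the proposed new step). The chelate may condense sluggishly with the hindered, electron-rich aldehyde, the oxa-Michael closure may stall, or DDQ may over-oxidise. The fallback uses known chemistry and sets out from 2 and 3. Claisen–Schmidt condensation (KOH, EtOH/H2O, rt) gives the chalcone (E)-1-[4-(benzyloxy)-2,6-dihydroxyphenyl]-3-[2,4-bis(benzyloxy)phenyl]prop-2-en-1-one F1. Oxidative cyclisation of it with I2 (10 mol%) in DMSO at 120 °C (oxa-Michael addition, alpha-iodination, loss of HI; both ortho hydroxyls are equivalent) comes back to the route at 8.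

Step 4. The iodide has two ortho substituents, and the copper co-catalyst could promote 5-endo cyclisation of the alkynylphenol to a furan. The fallback sets out from 9 and avoids an alkyne altogether. Suzuki–Miyaura coupling with commercial (E)-2-methyl-4-(4,4,5,5-tetramethyl-1,3,2-dioxaborolan-2-yl)but-3-en-2-ol (Pd(dppf)Cl2, K3PO4, dioxane/H2O, 80 °C) gives 7-(benzyloxy)-2-[2,4-bis(benzyloxy)phenyl]-5-hydroxy-6-[(E)-3-hydroxy-3-methylbut-1-en-1-yl]-4H-chromen-4-one F2. The hydrogenation conditions of step 5 then saturate the alkene and remove the benzyl groups, coming back to the route at 12.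

Step 5. The flavone C2=C3 bond may be over-reduced, or the propargylic/allylic C–O bond may be hydrogenolysed while the side chain passes through the alkene stage. The fallback sets out from 11 and separates the two events. Hydrogenation over Pd/C poisoned with ethylenediamine (H2, 1 atm, THF, rt), which does not cleave benzyl ethers or C–O bonds, saturates only the alkyne and gives 7-(benzyloxy)-2-[2,4-bis(benzyloxy)phenyl]-5-hydroxy-6-(3-hydroxy-3-methylbutyl)-4H-chromen-4-one F3. Transfer hydrogenolysis (Pd(OH)2/C, cyclohexa-1,4-diene, EtOH, 40 °C) then removes the benzyl ethers, coming back to the route at 12.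

**Further compounds**
F1 | step 2 | (E)-1-[4-(benzyloxy)-2,6-dihydroxyphenyl]-3-[2,4-bis(benzyloxy)phenyl]prop-2-en-1-one | O=C(/C=C/c1ccc(OCc2ccccc2)cc1OCc1ccccc1)c1c(O)cc(OCc2ccccc2)cc1O
F2 | step 4 | 7-(benzyloxy)-2-[2,4-bis(benzyloxy)phenyl]-5-hydroxy-6-[(E)-3-hydroxy-3-methylbut-1-en-1-yl]-4H-chromen-4-one | O=c1cc(-c2ccc(OCc3ccccc3)cc2OCc2ccccc2)oc2cc(OCc3ccccc3)c(/C=C/C(C)(C)O)c(O)c12
F3 | step 5 | 7-(benzyloxy)-2-[2,4-bis(benzyloxy)phenyl]-5-hydroxy-6-(3-hydroxy-3-methylbutyl)-4H-chromen-4-one | CC(C)(O)CCc1c(OCc2ccccc2)cc2oc(-c3ccc(OCc4ccccc4)cc3OCc3ccccc3)cc(=O)c2c1O
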